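**Late stall.** At late times the south run stands still: starting material reads 58.9% at 10.0 h and 58.7% at 15.0 h, while the colder south-east run, at 5 °C, is still falling at 30.0 h. The south run was charged with 0.666 M of coupling partner against 0.30 M of starting material, and by 15.0 h the readings show about 0.124 M of starting material consumed, which matches a part of that partner charge. The reckoning here takes the partner to decay on its own in the warm flask.

| flask | starting material | coupling partner | second substrate | temperature | remark | time |
|---|---|---|---|---|---|---|
| south-east | 0.073 M | 0.666 M | 0.37 M | 5 °C | run made earlier |  |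
| south | 0.30 M | 0.666 M | 0.37 M | 20 °C | run made earlier |  |
| north | 0.37 M | 0.72 M | 0.37 M | 5 °C | run made earlier |  |
| cedar | 0.12 M | 1.20 M | 0.370 M | 20 °C |  | 30 h |
| larch | 0.37 M | 0.666 M | 0.370 M | 20 °C |  | 15 h |

| run | time / h | target / % | starting material / % |
|---|---|---|---|
| south-east | 4.00 | 13.0 | 85.5 |
| south-east | 8.00 | 20.9 | 75.6 |
| south-east | 12.0 | 24.3 | 67.2 |
| south-east | 15.0 | 27.5 | 61.6 |
| south-east | 20.0 | 28.2 | 58.3 |
| south-east | 25.0 | 29.9 | 51.8 |
| south-east | 30.0 | 28.9 | 48.1 |
| south | 1.33 | 13.2 | 85.7 |
| south | 2.00 | 18.5 | 77.6 |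
| south | 3.00 | 21.2 | 72.0 |
| south | 4.00 | 18.5 | 67.2 |
| south | 6.00 | 20.6 | 61.0 |
| south | 10.0 | 22.3 | 58.9 |
| south | 15.0 | 20.2 | 58.7 |
| north | 6.00 | 17.8 | 80.3 |
| north | 12.0 | 25.5 | 66.0 |
| north | 20.0 | 26.4 | 59.8 |
| north | 25.0 | 27.9 | 53.2 |
| north | 30.0 | 27.2 | 49.4 |

(scatter of a reading: 1 percentage point)

- which of the two ends with the higher amount of target, in percent of the starting material charged ("neither" if they lie within 2 percentage points) (cedar / larch / neither)
- target at the end, in percent of the starting material charged, cedar
- target at the end, in percent of the starting material charged, larch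

- the numbers in the tables scatter with a standard deviation of 1 percentage point

**Two extremes.** If the stop were a clock indifferent to the partner charge, cedar would stop like south, with 58.8% of its starting material left. If the partner lasted, the early south loss of 0.116 h⁻¹, scaled to cedar's charge, would leave 0.189% at 30 h. A partner decaying in proportion to itself keeps the same clock at any charge, yet a larger charge couples faster throughout, so this reckoning puts cedar between the two.

**Reach.** Divide the fractional fall of starting material by the decay of partner: both follow the partner level, so time and that level drop out. What remains is the reach, a kind of selectivity factor: the logarithm of charged over remaining starting material, per mole per litre of partner charged, 0.797 M⁻¹ as read from south. In the late south readings target holds about 51.6% of the starting material consumed. So this reckoning gives cedar 38.4% left and 31.8% target, and larch, with south's partner charge, 21.2% target.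

**Forecast.** The forecast says neither, with 22.5% for cedar and 21% for larch: “It may push conversion further, but target sits near its maximum”. For cedar this differs from the reckoning above.

**Result.** The higher flask is cedar: cedar ends at 28.4%, larch at 20.4%.

    starting material + coupling partner ⇌ target (K = 12.0 M⁻¹, k = 8.06 × 10⁻⁵ M⁻¹ s⁻¹, Ea = 67.0 kJ mol⁻¹, ΔH = −74.0 kJ mol⁻¹)
    2 second substrate → self-condensation product (k = 1.63 × 10⁻⁵ M⁻¹ s⁻¹, Ea = 64.0 kJ mol⁻¹)
    target ⇌ isomer of the product (K = 0.990, k = 7.52 × 10⁻⁵ s⁻¹, Ea = 85.0 kJ mol⁻¹, ΔH = −27.0 kJ mol⁻¹)
    second substrate + coupling partner ⇌ second product (K = 0.880 M⁻¹, k = 3.62 × 10⁻⁴ M⁻¹ s⁻¹, Ea = 77.0 kJ mol⁻¹, ΔH = 22.0 kJ mol⁻¹)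
    coupling partner → decomposed reagent (k = 6.27 × 10⁻⁵ s⁻¹, Ea = 89.0 kJ mol⁻¹)
    (constants at 20 °C)

**Reach tested.** At the start of cedar, the loss to decomposed reagent uses partner 6.5 times as fast as the forward making of target. At 3.48 h that ratio is 13. Cedar's starting material stands at 34.5% at 15.0 h and 42.3% at 30.0 h, against the reckoned 38.4%. In the neighbour of cedar charged with 2.0 M of partner, the reach gives 20.3% of starting material left and 41.1% target; the computed flask holds 29.6% of starting material and 34.7% of target.

All runs come from a simulation for an exercise; the scatter is artificial.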